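The alder and elm runs, both at 10 mM of substrate, differ in their reagent, and the new flask lies between them.

| flask | substrate | reagent | remark | time |
|---|---|---|---|---|
| alder | 10 mM | 0.25 equiv | run made earlier |  |
| elm | 10 mM | 1 equiv | run made earlier |  |
| flask | 10 mM | 0.500 equiv |  | 50 min |

| run | time / min | target / % | substrate / % |
|---|---|---|---|
| alder | 0.417 | 10.7 | 52.3 |
| alder | 1.00 | 15.0 | 48.5 |
| alder | 3.00 | 13.9 | 45.4 |
| alder | 10.0 | 9.2 | 43.5 |
| alder | 30.0 | 7.6 | 39.5 |
| elm | 0.417 | 32.1 | 34.7 |
| elm | 1.00 | 45.0 | 20.2 |
| elm | 3.00 | 47.0 | 10.5 |
| elm | 10.0 | 33.7 | 3.9 |
| elm | 30.0 | 28.5 | 1.4 |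

(readings scatter by 0.5 percentage points)

- the analysis behind the earlier runs scatters by 0.5 percentage points, standard deviation

- the moment within 50 min at which there is most target
- the amount of target, in percent of the substrate charged, at that time
- earliest time at which at least nineteen twentieths of that best amount are there, in min
- latest time at which they still are, in min

*What do the runs show first?* In each, c(target) climbs within minutes, peaks and then falls back. The highest reading is 15.0 % at 1.00 min in alder and 47.0 % at 3.00 min in elm.

*What would you hold constant?* The highest target reading divided by the equivalents of reagent charged. Alder reads 60.0 % and elm 47.0 %.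

*But that isn't constant.* No, elm, with more reagent, reads lower than alder, and a scatter of 0.5 percentage points on those readings doesn't explain the gap. Still, the flask has twice alder's reagent, and elm has twice the flask's. It therefore stands midway on a logarithmic scale, so I take the geometric mean, 53.1 %, and call it the peak share.

*And your figure for the flask?* My own reckoning multiplies the peak share by 0.500 equiv, which gives 26.6 %.

*And the times?* I have no reckoning of my own for those, so I take the forecast's: the peak at 1.5 min, with the window from 0.95 min to 2.7 min. The forecast's amount is 26.5 %, and its ground is that “target scales as about equiv^0.8”. It rests on the same runs as mine, so the closeness of our amounts is no check.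

    substrate ⇌ tautomer (K = 0.650, k = 0.0870 s⁻¹)
    substrate + reagent → isomer of the product A (k = 1.40 L mol⁻¹ s⁻¹)
    reagent + tautomer → target (k = 9.90 L mol⁻¹ s⁻¹)
    reagent ⇌ dormant form (K = 0.980, k = 0.00460 s⁻¹)
    target ⇌ isomer of the product B (K = 1.60, k = 0.00230 s⁻¹)
    substrate + tautomer → side product (k = 0.0190 L mol⁻¹ s⁻¹)

The flask gives 28.1 % at 1.53 min, and the window runs from 0.942 min to 2.60 min, so the forecast holds within its margins; by 5.00 min the target is down to 22.6 %. The flask's peak share is 56.2 %. For the neighbouring flask with 2.00 equiv, the frozen 53.1 % asks for 106 %, more than the substrate charged; it gives 57.2 %, a peak share of 28.6 %. In the flask the reagent is the limiting reagent, with 0 % left at 50.0 min, whereas in that neighbour the substrate runs out first, 0 % remaining at 50.0 min beside 25 % of the reagent's own charge and 4.95 mM of dormant form.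

(The numbers in the tables were generated by integration with constants of no real substance; scatter was added.)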